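**Retrosynthetic overview**

- Isoamoritin is released from its 7,3'-bis-MOM ether by acidic methanolysis in the last step.
- The three aryl–CH2(prenyl) bonds at C6 and C8 (ring A) and C5' (ring B) are cut together. Each of these carbons sits next to an oxygen-bearing carbon (C6 between C5 and C7, C8 between C7 and C8a, C5' beside C4'), so C6 and C8 can be iodinated on the free 5,7-diol and C5' can be carried as a bromide from the start. This leads back to a (2S)-6,8-diiodo-5'-bromoflavanone and tributyl(prenyl)stannane, joined by a threefold Stille coupling.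
- The trihalide comes from NIS di-iodination of the (2S)-5,7,3'-trihydroxy-5'-bromo-4'-methoxyflavanone and MOM capping of 7-OH and 3'-OH, so all halogenation and strong acid precede the first prenyl group.
- The C2–C1' bond and the S centre come from a rhodium/chiral-diene 1,4-addition of an arylboronic acid to 5,7-bis(MOM-oxy)chromone. The boronic acid is made from 2,6-dibromoanisole by hydroxylation, MOM protection and C–H borylation.
- No ring is formed in the route: ring A and the pyranone ring arrive with the chromone, ring B with the anisole.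

Key step: step 9

Remark: flavanone numbering is used (ring A = benzo ring C5–C8 of the chroman-4-one, ring B = the 2-aryl group with primed locants); the descriptor in the target SMILES corresponds to 2S; 5,7-dihydroxychromone is taken as a purchasable fine chemical.

**Route**

Step 1
Reactants: 1 2,6-dibromoanisole
Product: 4 3-bromo-2-methoxyphenol, via (3-bromo-2-methoxyphenyl)lithium 2 (not isolated), via lithium (3-bromo-2-methoxyphenyl)trimethoxyborate 3 (not isolated)
Conditions: n-BuLi (1.0 equiv), THF, −78 °C; B(OMe)3, −78 °C to rt; then AcOH, 30% H2O2, 0 °C to rt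
Reagents that add atoms: hydrogen peroxide, OO
Why: Bromine–lithium exchange takes place once because the two C–Br bonds are equivalent and a second exchange on the aryllithium is much slower (lithium and the remaining bromine are meta, so no aryne can form), the aryllithium is trapped as the borate, and peroxide oxidation with 1,2-shift of the aryl group from boron to oxygen (boronate oxidation) delivers the phenol.

Step 2
Reactants: 4 3-bromo-2-methoxyphenol
Product: 5 1-bromo-2-methoxy-3-(methoxymethoxy)benzene
Conditions: MOMCl (1.3 equiv), i-Pr2NEt (1.6 equiv), CH2Cl2, 0 °C to rt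
Reagents that add atoms: chloromethyl methyl ether, COCCl
Why: O-Alkylation of the phenol with the reactive α-chloro ether under amine base (Williamson-type MOM protection) masks the hydroxyl so that it is not O-borylated in step 3 and cannot protonate the aryl–rhodium species in step 5.

Step 3
Reactants: 5 1-bromo-2-methoxy-3-(methoxymethoxy)benzene
Product: 7 [3-bromo-4-methoxy-5-(methoxymethoxy)phenyl]boronic acid, via pinacol arylboronate 6 (not isolated)
Conditions: [Ir(OMe)(cod)]2 (1.5 mol %), 4,4'-di-tert-butyl-2,2'-bipyridine (3 mol %), B2pin2 (1.0 equiv), THF, 80 °C; then NaIO4 (4 equiv), NH4OAc (3 equiv), acetone/H2O, rt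
Reagents that add atoms: bis(pinacolato)diboron, CC1(C)OB(OC1(C)C)B1OC(C)(C)C(C)(C)O1; water, O
Why: Iridium-catalysed C–H borylation is governed by sterics, and in this 1,2,3-trisubstituted arene only C5–H (para to OMe, meta to Br and to OMOM) has no ortho substituent, while the C–Br bond is inert to the iridium boryl catalyst; buffered periodate then cleaves the pinacol ester to the free boronic acid, which transmetalates to rhodium more readily than the ester, without touching the MOM ether.

Step 4
Reactants: 8 5,7-dihydroxy-4H-chromen-4-one (5,7-dihydroxychromone)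
Product: 10 5,7-bis(methoxymethoxy)-4H-chromen-4-one, via disodium 4-oxo-4H-chromene-5,7-diolate 9 (not isolated)
Conditions: NaH (2.5 equiv), DMF, 0 °C; then MOMCl (2.6 equiv), 0 °C to rt
Reagents that add atoms: chloromethyl methyl ether, COCCl
Why: Double deprotonation breaks the hydrogen bond between the 5-hydroxyl and the C4 carbonyl, so both phenoxides are alkylated by MOMCl (Williamson-type etherification) and the chromone enters step 5 without an acidic proton.

Step 5
Reactants: 7 [3-bromo-4-methoxy-5-(methoxymethoxy)phenyl]boronic acid; 10 5,7-bis(methoxymethoxy)-4H-chromen-4-one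
Product: 11 (2S)-2-[3-bromo-4-methoxy-5-(methoxymethoxy)phenyl]-5,7-bis(methoxymethoxy)chroman-4-one
Conditions: [RhCl(C2H4)2]2 (2.5 mol %), (1S,4S)-2,5-diphenylbicyclo[2.2.2]octa-2,5-diene (5.5 mol %), 7 (2.0 equiv), aqueous K3PO4 (0.5 equiv), toluene/H2O, 40 °C
Reagents that add atoms: none
Why: Hayashi–Miyaura asymmetric 1,4-addition, in which the aryl group passes from boron to a hydroxo-rhodium–diene complex (monovalent rhodium, inert to the C–Br bond), the chromone C2=C3 bond inserts into the Rh–aryl bond on the face left open by the C2-symmetric diene and the oxa-π-allyl rhodium is protonated by water, so that the ligand alone sets C2; the (S,S) diene is proposed on the assumption that the facial sense follows that known for cyclohex-2-enone, and the sense is to be verified on the first batch, the antipodal diene being used if it proves opposite.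

Step 6
Reactants: 11 (2S)-2-[3-bromo-4-methoxy-5-(methoxymethoxy)phenyl]-5,7-bis(methoxymethoxy)chroman-4-one
Product: 12 (2S)-2-(3-bromo-5-hydroxy-4-methoxyphenyl)-5,7-dihydroxychroman-4-one
Conditions: HCl (1.25 M in MeOH), 40 °C
Reagents that add atoms: none
Why: Acid-catalysed exchange of the three mixed formaldehyde acetals with methanol (standard MOM cleavage) frees the phenols, and without base no C3 enolate can form, so the C2–O1 bond is not opened and the S configuration is kept.

Step 7
Reactants: 12 (2S)-2-(3-bromo-5-hydroxy-4-methoxyphenyl)-5,7-dihydroxychroman-4-one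
Product: 13 (2S)-2-(3-bromo-5-hydroxy-4-methoxyphenyl)-5,7-dihydroxy-6,8-diiodochroman-4-one
Conditions: NIS (2.05 equiv), DMF, 0 °C, dark
Reagents that add atoms: N-iodosuccinimide, O=C1CCC(=O)N1I
Why: Electrophilic aromatic iodination, in which C6 and C8 of ring A each stand ortho or para to three oxygen substituents (phloroglucinol-type ring) and react much faster than C2' and C6' of ring B, which are activated by one hydroxyl only and deactivated by bromine, so two equivalents of NIS should stop at the 6,8-diiodide.

Step 8
Reactants: 13 (2S)-2-(3-bromo-5-hydroxy-4-methoxyphenyl)-5,7-dihydroxy-6,8-diiodochroman-4-one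
Product: 14 (2S)-2-[3-bromo-4-methoxy-5-(methoxymethoxy)phenyl]-5-hydroxy-6,8-diiodo-7-(methoxymethoxy)chroman-4-one
Conditions: MOMCl (2.3 equiv), i-Pr2NEt (2.6 equiv), CH2Cl2, 0 °C
Reagents that add atoms: chloromethyl methyl ether, COCCl
Why: Williamson-type MOM etherification is selective because the acidic 7-OH and the ordinary 3'-OH are alkylated under amine base whereas the 5-OH is held in a hydrogen bond to the C4 carbonyl and is flanked by C6–I, and the amine is too weak to open the pyranone ring, so C2 is untouched.

Step 9
Reactants: 14 (2S)-2-[3-bromo-4-methoxy-5-(methoxymethoxy)phenyl]-5-hydroxy-6,8-diiodo-7-(methoxymethoxy)chroman-4-one; 15 tributyl(3-methylbut-2-en-1-yl)stannane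
Product: 16 (2S)-5-hydroxy-7-(methoxymethoxy)-2-[4-methoxy-3-(methoxymethoxy)-5-(3-methylbut-2-en-1-yl)phenyl]-6,8-bis(3-methylbut-2-en-1-yl)chroman-4-one
Conditions: 15 (4.5 equiv), Pd2(dba)3 (7.5 mol %), P(t-Bu)3 (18 mol %), degassed DMF, 70 °C, dark
Reagents that add atoms: none
Why: This is a threefold Migita–Kosugi–Stille coupling in which monoligated zerovalent palladium inserts in turn into the two C–I bonds of ring A and the C–Br bond of ring B, the allylic stannane hands its prenyl group to each arylpalladium halide (the primary and tertiary σ-allyl forms equilibrate through the η3-allyl complex), and reductive elimination forms the C6–CH2, C8–CH2 and C5'–CH2 bonds with loss of Bu3SnI or Bu3SnBr. The closest known reaction is the Stille coupling of single aryl iodides and bromides with tributyl(prenyl)stannane to give linear prenylarenes, here run three times on one substrate. No ring is closed and no stereocentre is formed; C2 keeps its S configuration because the medium holds neither base nor fluoride, so the C3 enolate needed for retro-oxa-Michael opening to the chalcone never forms. The selectivity required is linear over branched transfer at all three sites, and sterics should secure it: every arylpalladium is ortho-substituted (C6 and C8 on both sides by oxygen-bearing carbons, C5' by the C4' methoxy carbon) and carries the bulky P(t-Bu)3, so palladium sits on the primary CH2 of the allyl unit and the C–C bond forms at that unsubstituted terminus. No discrimination between the halides is needed since all three must react; the excess stannane and the high activity of the phosphine towards aryl bromides should drive the third coupling to completion, while the 5-OH stays in its hydrogen bond to C4=O and does not protonate the stannane.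

Step 10
Reactants: 16 (2S)-5-hydroxy-7-(methoxymethoxy)-2-[4-methoxy-3-(methoxymethoxy)-5-(3-methylbut-2-en-1-yl)phenyl]-6,8-bis(3-methylbut-2-en-1-yl)chroman-4-one
Product: 17 isoamoritin, (2S)-5,7-dihydroxy-2-[3-hydroxy-4-methoxy-5-(3-methylbut-2-en-1-yl)phenyl]-6,8-bis(3-methylbut-2-en-1-yl)chroman-4-one
Conditions: HCl (0.5 M in MeOH), rt to 40 °C
Reagents that add atoms: none
Why: Acid-catalysed exchange of the two MOM acetals with methanol under dilute, cool conditions should release the 7- and 3'-hydroxyls faster than the trisubstituted prenyl alkenes are protonated (which would lead to dimethylchroman rings), and C2 is not epimerised because no base is present.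

**Compound list**

1 | 2,6-dibromoanisole (1,3-dibromo-2-methoxybenzene) | COc1c(Br)cccc1Br | starting material
2 | (3-bromo-2-methoxyphenyl)lithium | [Li]c1cccc(Br)c1OC | intermediate
3 | lithium (3-bromo-2-methoxyphenyl)trimethoxyborate | [Li+].CO[B-](OC)(OC)c1cccc(Br)c1OC | intermediate
4 | 3-bromo-2-methoxyphenol | COc1c(O)cccc1Br | intermediate
5 | 1-bromo-2-methoxy-3-(methoxymethoxy)benzene | COCOc1cccc(Br)c1OC | intermediate
6 | 2-[3-bromo-4-methoxy-5-(methoxymethoxy)phenyl]-4,4,5,5-tetramethyl-1,3,2-dioxaborolane | COCOc1cc(B2OC(C)(C)C(C)(C)O2)cc(Br)c1OC | intermediate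
7 | [3-bromo-4-methoxy-5-(methoxymethoxy)phenyl]boronic acid | COCOc1cc(B(O)O)cc(Br)c1OC | intermediate
8 | 5,7-dihydroxy-4H-chromen-4-one | O=c1ccoc2cc(O)cc(O)c12 | starting material
9 | disodium 4-oxo-4H-chromene-5,7-diolate | O=c1ccoc2cc([O-])cc([O-])c12.[Na+].[Na+] | intermediate
10 | 5,7-bis(methoxymethoxy)-4H-chromen-4-one | O=c1ccoc2cc(OCOC)cc(OCOC)c12 | intermediate
11 | (2S)-2-[3-bromo-4-methoxy-5-(methoxymethoxy)phenyl]-5,7-bis(methoxymethoxy)chroman-4-one | COc1c(OCOC)cc([C@@H]2CC(=O)c3c(OCOC)cc(OCOC)cc3O2)cc1Br | intermediate
12 | (2S)-2-(3-bromo-5-hydroxy-4-methoxyphenyl)-5,7-dihydroxychroman-4-one | COc1c(O)cc([C@@H]2CC(=O)c3c(O)cc(O)cc3O2)cc1Br | intermediate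
13 | (2S)-2-(3-bromo-5-hydroxy-4-methoxyphenyl)-5,7-dihydroxy-6,8-diiodochroman-4-one | COc1c(O)cc([C@@H]2CC(=O)c3c(O)c(I)c(O)c(I)c3O2)cc1Br | intermediate
14 | (2S)-2-[3-bromo-4-methoxy-5-(methoxymethoxy)phenyl]-5-hydroxy-6,8-diiodo-7-(methoxymethoxy)chroman-4-one | COc1c(OCOC)cc([C@@H]2CC(=O)c3c(O)c(I)c(OCOC)c(I)c3O2)cc1Br | intermediate
15 | tributyl(3-methylbut-2-en-1-yl)stannane | CCCC[Sn](CCCC)(CCCC)CC=C(C)C | starting material
16 | (2S)-5-hydroxy-7-(methoxymethoxy)-2-[4-methoxy-3-(methoxymethoxy)-5-(3-methylbut-2-en-1-yl)phenyl]-6,8-bis(3-methylbut-2-en-1-yl)chroman-4-one | COc1c(OCOC)cc([C@@H]2CC(=O)c3c(O)c(CC=C(C)C)c(OCOC)c(CC=C(C)C)c3O2)cc1CC=C(C)C | intermediate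
17 | isoamoritin | COc1c(O)cc([C@@H]2CC(=O)c3c(O)c(CC=C(C)C)c(O)c(CC=C(C)C)c3O2)cc1CC=C(C)C | target

**Step count and risks**

Total step count: 10. Longest linear sequence: 9 steps (steps 1–3 and 5–10); step 4 is a one-step side branch.

Steps most likely to fail:

Step 9. The prenyl unit may be transferred through its substituted terminus at one or more of the three positions (1,1-dimethylallyl in place of prenyl), or coupling may stop short with reduction of a carbon–halogen bond, giving mixtures that are hard to separate. The fallback sets out from 14. A threefold Stille coupling with allyltributylstannane (Pd(PPh3)4, DMF, 80 °C), whose symmetric allyl group leaves no regiochemical choice, should give (2S)-5-hydroxy-7-(methoxymethoxy)-2-[4-methoxy-3-(methoxymethoxy)-5-(prop-2-en-1-yl)phenyl]-6,8-di(prop-2-en-1-yl)chroman-4-one F1. A threefold olefin cross-metathesis of F1 with 2-methylbut-2-ene as co-solvent and second-generation Grubbs catalyst in CH2Cl2 at 40 °C then turns each allyl group into a prenyl group, and the route is rejoined at 16.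

Step 5. Facial selectivity may be poor with the electron-rich, 5-substituted chromone, or enantiomeric purity may erode through base-promoted opening and reclosure of the pyranone ring during the reaction. The fallback sets out from 7 and 10. The addition is run with the achiral and more active [Rh(OH)(cod)]2 in dioxane/water to give racemic 2-[3-bromo-4-methoxy-5-(methoxymethoxy)phenyl]-5,7-bis(methoxymethoxy)chroman-4-one F2, and the enantiomers are separated by preparative HPLC on a polysaccharide chiral stationary phase. The (2S) enantiomer is 11, where the route is rejoined; the (2R)-2-[3-bromo-4-methoxy-5-(methoxymethoxy)phenyl]-5,7-bis(methoxymethoxy)chroman-4-one F3 is set aside.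

Step 10. The freed 5- and 7-hydroxyls may add under acid to the neighbouring prenyl double bonds (closure to dimethylchroman rings), or methanol may add to the alkenes, before the hindered 7-O-MOM group is fully cleaved. The fallback sets out from 13 and replaces acetal by silyl protection, so that the end game needs no protic acid. TBSCl and imidazole in DMF at 0 °C to rt should give (2S)-2-[3-bromo-5-(tert-butyldimethylsilyloxy)-4-methoxyphenyl]-7-(tert-butyldimethylsilyloxy)-5-hydroxy-6,8-diiodochroman-4-one F4, the 5-OH again staying free. The threefold Stille coupling with 15 under the conditions of step 9 should give (2S)-7-(tert-butyldimethylsilyloxy)-2-[3-(tert-butyldimethylsilyloxy)-4-methoxy-5-(3-methylbut-2-en-1-yl)phenyl]-5-hydroxy-6,8-bis(3-methylbut-2-en-1-yl)chroman-4-one F5. HF·pyridine in THF/pyridine at 0 °C then removes both silyl groups and the route is rejoined at 17.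

**Further compounds**

F1 | step 9 | (2S)-5-hydroxy-7-(methoxymethoxy)-2-[4-methoxy-3-(methoxymethoxy)-5-(prop-2-en-1-yl)phenyl]-6,8-di(prop-2-en-1-yl)chroman-4-one | COc1c(OCOC)cc([C@@H]2CC(=O)c3c(O)c(CC=C)c(OCOC)c(CC=C)c3O2)cc1CC=C
F2 | step 5 | racemic 2-[3-bromo-4-methoxy-5-(methoxymethoxy)phenyl]-5,7-bis(methoxymethoxy)chroman-4-one | COc1c(OCOC)cc(C2CC(=O)c3c(OCOC)cc(OCOC)cc3O2)cc1Br
F3 | step 5 | (2R)-2-[3-bromo-4-methoxy-5-(methoxymethoxy)phenyl]-5,7-bis(methoxymethoxy)chroman-4-one | COc1c(OCOC)cc([C@H]2CC(=O)c3c(OCOC)cc(OCOC)cc3O2)cc1Br
F4 | step 10 | (2S)-2-[3-bromo-5-(tert-butyldimethylsilyloxy)-4-methoxyphenyl]-7-(tert-butyldimethylsilyloxy)-5-hydroxy-6,8-diiodochroman-4-one | COc1c(O[Si](C)(C)C(C)(C)C)cc([C@@H]2CC(=O)c3c(O)c(I)c(O[Si](C)(C)C(C)(C)C)c(I)c3O2)cc1Br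
F5 | step 10 | (2S)-7-(tert-butyldimethylsilyloxy)-2-[3-(tert-butyldimethylsilyloxy)-4-methoxy-5-(3-methylbut-2-en-1-yl)phenyl]-5-hydroxy-6,8-bis(3-methylbut-2-en-1-yl)chroman-4-one | COc1c(O[Si](C)(C)C(C)(C)C)cc([C@@H]2CC(=O)c3c(O)c(CC=C(C)C)c(O[Si](C)(C)C(C)(C)C)c(CC=C(C)C)c3O2)cc1CC=C(C)C
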